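1. Numbering is that of the natural product (C1–C15; O1 is the ring oxygen between C7 and C13). The side chain is cut at C3=C4 (Z-selective Peterson olefination) and at C5–C6 (chloroacetate syn-aldol, both stereocenters), leading back to an oxocene C6 aldehyde.
2. The ring chloroalkene C9=C10(Cl) is traced to a temporary C9 ketone next to a C10 CCl2 group; reductive enol triflation and triflate reduction remove this carbonyl, which is not in the target.
3. Only one ring is formed, in step 9: the eight-membered ring O1–C7–C8–C9–C10–C11–C12–C13 is closed at C10–C11 by a bromine-atom-transfer radical cyclization of an acyclic keto ether, which also installs the C12 bromide.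
4. The feature that makes this possible is a bromodichloromethyl ketone (C9 carbonyl, C10 as CCl2Br) tied through the C7–O1–C13 ether to the terminal C11=C12 vinyl group; C10 serves first as radical precursor and later as the vinyl chloride carbon.
5. The acyclic precursor is assembled from (R)-1,2-epoxybutane (C12–C15), a sulfonium methylide (C11), bromoacetic acid (C6, C7; C7 set by auxiliary alkylation), a bromoacetamide (C8, C9) and dichloromethane (C10).

Key step: step 9

Remark: (4R)-4-benzyl-3-(2-chloroacetyl)-1,3-oxazolidin-2-one and 1,3-bis(triisopropylsilyl)propyne are taken as purchasable catalogue reagents.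

Step 1
Reactants: 1 (R)-1,2-epoxybutane; 2 trimethylsulfonium iodide
Product: 3 (R)-pent-1-en-3-ol
Conditions: 2 (3 equiv), n-BuLi (3 equiv), THF, −10 °C to rt
Reagents that add atoms: none
Why: Dimethylsulfonium methylide opens the epoxide at its CH2 carbon and a second ylide-mediated elimination of dimethyl sulfide gives the one-carbon-homologated allylic alcohol (sulfonium ylide epoxide-to-allylic-alcohol homologation); the C13 stereocenter is carried over unchanged from 1.

Step 2
Reactants: 3 (R)-pent-1-en-3-ol; 4 bromoacetic acid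
Product: 5 2-{[(3R)-pent-1-en-3-yl]oxy}acetic acid
Conditions: NaH (2.5 equiv), THF, 0 °C to rt; then 1 M HCl
Reagents that add atoms: none
Why: Williamson etherification of the sodium alkoxide with sodium bromoacetate (SN2 at a primary α-halo carboxylate) should proceed without touching the stereocenter.

Step 3
Reactants: 5 2-{[(3R)-pent-1-en-3-yl]oxy}acetic acid; 6 (S)-4-benzyl-1,3-oxazolidin-2-one
Product: 8 (4S)-4-benzyl-3-(2-{[(3R)-pent-1-en-3-yl]oxy}acetyl)-1,3-oxazolidin-2-one, via mixed pivalic anhydride 7 (not isolated)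
Conditions: PivCl, Et3N, THF, −78 to 0 °C; then lithiated 6 (6, n-BuLi, THF, −78 °C), −78 to 0 °C
Reagents that add atoms: pivaloyl chloride CC(C)(C)C(Cl)=O (its acyl group is present only in intermediate 7)
Why: The lithiated oxazolidinone should attack the less hindered glycolyl carbonyl of the mixed anhydride (standard N-acylation for auxiliary loading).

Step 4
Reactants: 8 (4S)-4-benzyl-3-(2-{[(3R)-pent-1-en-3-yl]oxy}acetyl)-1,3-oxazolidin-2-one; 9 2-bromo-N-methoxy-N-methylacetamide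
Product: 11 (4S)-4-benzyl-3-[(2R)-4-[methoxy(methyl)amino]-4-oxo-2-{[(3R)-pent-1-en-3-yl]oxy}butanoyl]-1,3-oxazolidin-2-one, via sodium Z-enolate 10 (not isolated)
Conditions: NaN(SiMe3)2, THF, −78 °C; then 9, −78 to −45 °C
Reagents that add atoms: none
Why: Evans-type auxiliary alkylation of the chelated Z-glycolate enolate with a reactive α-bromo amide; the electrophile enters anti to the benzyl group, which sets C7 as (R).

Step 5
Reactants: 11 (4S)-4-benzyl-3-[(2R)-4-[methoxy(methyl)amino]-4-oxo-2-{[(3R)-pent-1-en-3-yl]oxy}butanoyl]-1,3-oxazolidin-2-one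
Product: 12 (3R)-4-hydroxy-N-methoxy-N-methyl-3-{[(3R)-pent-1-en-3-yl]oxy}butanamide
Conditions: NaBH4, THF/H2O, 0 °C to rt
Reagents that add atoms: none
Why: Borohydride should reduce the activated exocyclic imide carbonyl to the primary C6 alcohol and release the auxiliary while the less electrophilic Weinreb amide is kept (chemoselective reductive auxiliary cleavage).

Step 6
Reactants: 12 (3R)-4-hydroxy-N-methoxy-N-methyl-3-{[(3R)-pent-1-en-3-yl]oxy}butanamide
Product: 13 (3R)-4-[(tert-butyldimethylsilyl)oxy]-N-methoxy-N-methyl-3-{[(3R)-pent-1-en-3-yl]oxy}butanamide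
Conditions: TBSCl, imidazole, DMF, rt
Reagents that add atoms: tert-butyldimethylsilyl chloride CC(C)(C)[Si](C)(C)Cl
Why: Silylation of the primary alcohol blocks lactonisation onto the amide and protects C6–OH through the radical and reductive steps (standard silyl ether formation).

Step 7
Reactants: 13 (3R)-4-[(tert-butyldimethylsilyl)oxy]-N-methoxy-N-methyl-3-{[(3R)-pent-1-en-3-yl]oxy}butanamide; 14 dichloromethane
Product: 16 (4R)-5-[(tert-butyldimethylsilyl)oxy]-1,1-dichloro-4-{[(3R)-pent-1-en-3-yl]oxy}pentan-2-one, via lithium hemiaminal adduct 15 (not isolated)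
Conditions: 14, LiN(i-Pr)2, THF, −100 °C; then 13, −100 to −78 °C; AcOH, −78 °C
Reagents that add atoms: none
Why: Dichloromethyllithium should add only once because the chelated tetrahedral adduct survives until the cold acidic quench (Weinreb ketone synthesis with a carbenoid nucleophile), which brings in C10 with both chlorines.

Step 8
Reactants: 16 (4R)-5-[(tert-butyldimethylsilyl)oxy]-1,1-dichloro-4-{[(3R)-pent-1-en-3-yl]oxy}pentan-2-one
Product: 18 (4R)-1-bromo-5-[(tert-butyldimethylsilyl)oxy]-1,1-dichloro-4-{[(3R)-pent-1-en-3-yl]oxy}pentan-2-one, via lithium dichloroenolate 17 (not isolated)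
Conditions: LiN(SiMe3)2 (1.0 equiv), THF, −78 °C; then NBS, −78 °C; pH 7 buffer
Reagents that add atoms: N-bromosuccinimide O=C1CCC(=O)N1Br
Why: The CHCl2 proton is by far the most acidic one, so one equivalent of base should give only the α,α-dichloro enolate, which is brominated at carbon (enolate α-halogenation) before the C8 position can enolise and expel the C7 alkoxy group.

Step 9
Reactants: 18 (4R)-1-bromo-5-[(tert-butyldimethylsilyl)oxy]-1,1-dichloro-4-{[(3R)-pent-1-en-3-yl]oxy}pentan-2-one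
Product: 19 (2R,7S,8R)-7-bromo-2-{[(tert-butyldimethylsilyl)oxy]methyl}-5,5-dichloro-8-ethyloxocan-4-one
Conditions: CuBr (20 mol %), tris(2-pyridylmethyl)amine (TPA, 20 mol %), AIBN (10 mol %), 1,2-dichloroethane (0.005 M), 80 °C
Reagents that add atoms: none
Why: Proposed new method: monovalent copper (CuBr/TPA) abstracts the bromine atom of the C10 CCl2Br group of 18, the electrophilic α,α-dichloro-α-keto radical adds to the unsubstituted terminus C11 of the C11=C12 vinyl group, and the secondary C12 radical takes bromine back from the divalent copper bromide complex, which regenerates the catalyst. The closest known reaction type is the copper-catalysed 8-endo halogen-atom-transfer cyclization of alkenyl trichloroacetates to eight-membered lactones, supported by the 8-endo closures of α-carbonyl radicals onto terminal alkenes; it has not been shown for a bromodichloromethyl ketone closing an oxocane. The ring O1–C7–C8–C9–C10–C11–C12–C13 closes in the 8-endo-trig mode, which should beat 7-exo attack at C12 because the electrophilic radical prefers the less hindered CH2 terminus and the C7–O1–C13 ether with its two branched α-carbons holds the chain ends close. The new C12 stereocenter is controlled by the neighbouring C13 centre: the bulky copper bromide complex should deliver bromine to the ring face opposite the C13 ethyl group, giving the 12,13-trans (12S) bromide. The step needs cyclization to win over 1,6-hydrogen transfer from C13–H and over intermolecular addition, which high dilution, the polarity match of radical and alkene and fast reversible bromine transfer are meant to secure, and it needs bromine rather than chlorine transfer, which the much weaker C–Br bond of the CCl2Br group and a bromide-only copper source secure. C7 and C13 are not touched, and the C9 carbonyl with the two C10 chlorines is the handle from which steps 10 and 11 make the C9=C10 chloroalkene.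

Step 10
Reactants: 19 (2R,7S,8R)-7-bromo-2-{[(tert-butyldimethylsilyl)oxy]methyl}-5,5-dichloro-8-ethyloxocan-4-one
Product: 21 (2R,4Z,7S,8R)-7-bromo-2-{[(tert-butyldimethylsilyl)oxy]methyl}-5-chloro-8-ethyl-3,6,7,8-tetrahydro-2H-oxocin-4-yl trifluoromethanesulfonate, via trimethylsilyl enol ether 20 (not isolated)
Conditions: Zn dust, TMSCl, THF, 0 °C; filtration and concentration; then PhNTf2, CsF, DME, 0 °C to rt
Reagents that add atoms: chlorotrimethylsilane C[Si](C)(C)Cl (silicon present only in intermediate 20); N-phenylbis(trifluoromethanesulfonimide) O=S(=O)(N(c1ccccc1)S(=O)(=O)C(F)(F)F)C(F)(F)F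
Why: Two-electron reduction of the activated α,α-dichloro ketone should give a regiodefined zinc α-chloro enolate that is O-silylated at once (reductive silylation of an α-halo ketone, unactivated secondary C–Br inert), and fluoride-triggered O-triflation then fixes the C9=C10 enol double bond, for which the ring allows only the cis ring geometry.

Step 11
Reactants: 21 (2R,4Z,7S,8R)-7-bromo-2-{[(tert-butyldimethylsilyl)oxy]methyl}-5-chloro-8-ethyl-3,6,7,8-tetrahydro-2H-oxocin-4-yl trifluoromethanesulfonate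
Product: 22 tert-butyl{[(2R,4E,7S,8R)-7-bromo-5-chloro-8-ethyl-3,6,7,8-tetrahydro-2H-oxocin-2-yl]methoxy}dimethylsilane
Conditions: Pd(OAc)2 (5 mol %), dppp (5 mol %), Et3SiH, DMF, 60 °C
Reagents that add atoms: none
Why: Zerovalent palladium should insert into the C9–OTf bond much faster than into the vinyl C–Cl or the secondary C–Br bond, and hydride transfer from the silane then gives the C9–H chloroalkene (palladium-catalysed reduction of an enol triflate; β-chloride elimination would need a cyclooctyne).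

Step 12
Reactants: 22 tert-butyl{[(2R,4E,7S,8R)-7-bromo-5-chloro-8-ethyl-3,6,7,8-tetrahydro-2H-oxocin-2-yl]methoxy}dimethylsilane
Product: 23 [(2R,4E,7S,8R)-7-bromo-5-chloro-8-ethyl-3,6,7,8-tetrahydro-2H-oxocin-2-yl]methanol
Conditions: HF·pyridine, pyridine, THF, 0 °C to rt
Reagents that add atoms: none
Why: Buffered fluoride should cleave the primary silyl ether without base-induced elimination of the secondary bromide (standard desilylation).

Step 13
Reactants: 23 [(2R,4E,7S,8R)-7-bromo-5-chloro-8-ethyl-3,6,7,8-tetrahydro-2H-oxocin-2-yl]methanol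
Product: 24 (2R,4E,7S,8R)-7-bromo-5-chloro-8-ethyl-3,6,7,8-tetrahydro-2H-oxocine-2-carbaldehyde
Conditions: Dess–Martin periodinane, CH2Cl2, 0 °C to rt; used crude
Reagents that add atoms: none
Why: Dess–Martin oxidation under neutral conditions should give the α-alkoxy aldehyde without epimerisation at C7.

Step 14
Reactants: 24 (2R,4E,7S,8R)-7-bromo-5-chloro-8-ethyl-3,6,7,8-tetrahydro-2H-oxocine-2-carbaldehyde; 25 (4R)-4-benzyl-3-(2-chloroacetyl)-1,3-oxazolidin-2-one
Product: 28 (4R)-4-benzyl-3-[(2R,3S)-3-[(2R,4E,7S,8R)-7-bromo-5-chloro-8-ethyl-3,6,7,8-tetrahydro-2H-oxocin-2-yl]-2-chloro-3-hydroxypropanoyl]-1,3-oxazolidin-2-one, via dibutylboron Z-enolate 26 (not isolated), via boron aldolate 27 (not isolated)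
Conditions: 25, Bu2BOTf, i-Pr2NEt, CH2Cl2, −78 to 0 °C; then 24, −78 to 0 °C; pH 7 buffer, MeOH, H2O2, 0 °C
Reagents that add atoms: dibutylboron trifluoromethanesulfonate CCCCB(CCCC)OS(=O)(=O)C(F)(F)F (boron present only in intermediates 26 and 27)
Why: Evans syn-aldol reaction through a closed Zimmerman–Traxler transition state of the Z-boron enolate; the (R)-benzyl auxiliary fixes the absolute sense and should override the small facial bias of the α-alkoxy aldehyde, giving the 5,6-syn chlorohydrin with the C5 and C6 configurations of the target.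

Step 15
Reactants: 28 (4R)-4-benzyl-3-[(2R,3S)-3-[(2R,4E,7S,8R)-7-bromo-5-chloro-8-ethyl-3,6,7,8-tetrahydro-2H-oxocin-2-yl]-2-chloro-3-hydroxypropanoyl]-1,3-oxazolidin-2-one
Product: 29 (2R,3S)-3-[(2R,4E,7S,8R)-7-bromo-5-chloro-8-ethyl-3,6,7,8-tetrahydro-2H-oxocin-2-yl]-2-chloro-3-hydroxy-N-methoxy-N-methylpropanamide
Conditions: MeNH(OMe)·HCl, AlMe3, CH2Cl2, −20 to 0 °C
Reagents that add atoms: N,O-dimethylhydroxylamine hydrochloride CNOC.Cl
Why: Aluminium amide transamination, assisted by the free β-hydroxyl group, should cleave the exocyclic imide carbonyl without epimerising the α-chloro centre (standard conversion of an aldol adduct into a Weinreb amide).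

Step 16
Reactants: 29 (2R,3S)-3-[(2R,4E,7S,8R)-7-bromo-5-chloro-8-ethyl-3,6,7,8-tetrahydro-2H-oxocin-2-yl]-2-chloro-3-hydroxy-N-methoxy-N-methylpropanamide
Product: 30 (2R,3S)-3-[(2R,4E,7S,8R)-7-bromo-5-chloro-8-ethyl-3,6,7,8-tetrahydro-2H-oxocin-2-yl]-2-chloro-N-methoxy-N-methyl-3-[(triethylsilyl)oxy]propanamide
Conditions: TESOTf, 2,6-lutidine, CH2Cl2, −78 to 0 °C
Reagents that add atoms: triethylsilyl trifluoromethanesulfonate CC[Si](CC)(CC)OS(=O)(=O)C(F)(F)F
Why: Silylation of the C6 hydroxyl prevents retro-aldol cleavage and epoxide closure onto the C5 chloride in the following basic steps (standard silyl ether formation).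

Step 17
Reactants: 30 (2R,3S)-3-[(2R,4E,7S,8R)-7-bromo-5-chloro-8-ethyl-3,6,7,8-tetrahydro-2H-oxocin-2-yl]-2-chloro-N-methoxy-N-methyl-3-[(triethylsilyl)oxy]propanamide
Product: 32 (2R,3S)-3-[(2R,4E,7S,8R)-7-bromo-5-chloro-8-ethyl-3,6,7,8-tetrahydro-2H-oxocin-2-yl]-2-chloro-3-[(triethylsilyl)oxy]propanal, via aluminium hemiaminal 31 (not isolated)
Conditions: i-Bu2AlH, CH2Cl2, −78 °C; aqueous Rochelle salt
Reagents that add atoms: diisobutylaluminium hydride CC(C)C[AlH]CC(C)C (aluminium present only in intermediate 31)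
Why: The chelated tetrahedral intermediate of the Weinreb amide reduction should hold until work-up, so the α-chloro aldehyde (C4) is released without over-reduction and at a temperature where the bromide and the chloroalkene are inert.

Step 18
Reactants: 32 (2R,3S)-3-[(2R,4E,7S,8R)-7-bromo-5-chloro-8-ethyl-3,6,7,8-tetrahydro-2H-oxocin-2-yl]-2-chloro-3-[(triethylsilyl)oxy]propanal; 33 1,3-bis(triisopropylsilyl)prop-1-yne
Product: 35 triethyl{[(1S,2S,3Z)-1-[(2R,4E,7S,8R)-7-bromo-5-chloro-8-ethyl-3,6,7,8-tetrahydro-2H-oxocin-2-yl]-2-chloro-6-[tri(propan-2-yl)silyl]hex-3-en-5-yn-1-yl]oxy}silane, via lithium β-silyl alkoxide 34 (not isolated)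
Conditions: 33, n-BuLi, THF, −20 °C; then 32, −78 °C to rt
Reagents that add atoms: none
Why: Peterson olefination with the bulky lithiated bis-silylpropyne should add to the aldehyde with anti selectivity and lose silanolate by syn elimination to give the Z-enyne, and the stabilised, hindered anion should add faster than it deprotonates the α-chloro aldehyde.

Step 19
Reactants: 35 triethyl{[(1S,2S,3Z)-1-[(2R,4E,7S,8R)-7-bromo-5-chloro-8-ethyl-3,6,7,8-tetrahydro-2H-oxocin-2-yl]-2-chloro-6-[tri(propan-2-yl)silyl]hex-3-en-5-yn-1-yl]oxy}silane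
Product: 36 (1S,2S,3Z)-1-[(2R,4E,7S,8R)-7-bromo-5-chloro-8-ethyl-3,6,7,8-tetrahydro-2H-oxocin-2-yl]-2-chlorohex-3-en-5-yn-1-ol
Conditions: Bu4NF, AcOH, THF, 0 °C to rt
Reagents that add atoms: none
Why: Acetic acid-buffered fluoride should cleave the alkynyl C–Si bond and the triethylsilyl ether without producing a free alkoxide that could close an epoxide onto the C5 chloride or eliminate the C12 bromide (global desilylation).

Compound list
1 | (R)-1,2-epoxybutane | CC[C@@H]1CO1 | starting material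
2 | trimethylsulfonium iodide | C[S+](C)C.[I-] | starting material
3 | (R)-pent-1-en-3-ol | C=C[C@@H](CC)O | intermediate
4 | bromoacetic acid | OC(=O)CBr | starting material
5 | 2-{[(3R)-pent-1-en-3-yl]oxy}acetic acid | C=C[C@@H](CC)OCC(=O)O | intermediate
6 | (S)-4-benzyl-1,3-oxazolidin-2-one | O=C1N[C@@H](Cc2ccccc2)CO1 | starting material
7 | mixed pivalic anhydride of 5 | C=C[C@@H](CC)OCC(=O)OC(=O)C(C)(C)C | intermediate (not isolated)
8 | (4S)-4-benzyl-3-(2-{[(3R)-pent-1-en-3-yl]oxy}acetyl)-1,3-oxazolidin-2-one | C=C[C@@H](CC)OCC(=O)N1[C@@H](Cc2ccccc2)COC1=O | intermediate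
9 | 2-bromo-N-methoxy-N-methylacetamide | CON(C)C(=O)CBr | starting material
10 | sodium Z-enolate of 8 | C=C[C@@H](CC)O/C=C(\[O-])N1[C@@H](Cc2ccccc2)COC1=O.[Na+] | intermediate (not isolated)
11 | (4S)-4-benzyl-3-[(2R)-4-[methoxy(methyl)amino]-4-oxo-2-{[(3R)-pent-1-en-3-yl]oxy}butanoyl]-1,3-oxazolidin-2-one | C=C[C@@H](CC)O[C@H](CC(=O)N(C)OC)C(=O)N1[C@@H](Cc2ccccc2)COC1=O | intermediate
12 | (3R)-4-hydroxy-N-methoxy-N-methyl-3-{[(3R)-pent-1-en-3-yl]oxy}butanamide | C=C[C@@H](CC)O[C@H](CC(=O)N(C)OC)CO | intermediate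
13 | (3R)-4-[(tert-butyldimethylsilyl)oxy]-N-methoxy-N-methyl-3-{[(3R)-pent-1-en-3-yl]oxy}butanamide | C=C[C@@H](CC)O[C@H](CC(=O)N(C)OC)CO[Si](C)(C)C(C)(C)C | intermediate
14 | dichloromethane | ClCCl | starting material
15 | lithium hemiaminal adduct of 13 with dichloromethyllithium (C9 configuration open) | C=C[C@@H](CC)O[C@H](CC([O-])(N(C)OC)C(Cl)Cl)CO[Si](C)(C)C(C)(C)C.[Li+] | intermediate (not isolated)
16 | (4R)-5-[(tert-butyldimethylsilyl)oxy]-1,1-dichloro-4-{[(3R)-pent-1-en-3-yl]oxy}pentan-2-one | C=C[C@@H](CC)O[C@H](CC(=O)C(Cl)Cl)CO[Si](C)(C)C(C)(C)C | intermediate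
17 | lithium dichloroenolate of 16 | C=C[C@@H](CC)O[C@H](CC([O-])=C(Cl)Cl)CO[Si](C)(C)C(C)(C)C.[Li+] | intermediate (not isolated)
18 | (4R)-1-bromo-5-[(tert-butyldimethylsilyl)oxy]-1,1-dichloro-4-{[(3R)-pent-1-en-3-yl]oxy}pentan-2-one | C=C[C@@H](CC)O[C@H](CC(=O)C(Cl)(Cl)Br)CO[Si](C)(C)C(C)(C)C | intermediate
19 | (2R,7S,8R)-7-bromo-2-{[(tert-butyldimethylsilyl)oxy]methyl}-5,5-dichloro-8-ethyloxocan-4-one | CC(C)(C)[Si](C)(C)OC[C@H]1CC(=O)C(Cl)(Cl)C[C@H](Br)[C@@H](CC)O1 | intermediate
20 | tert-butyl{[(2R,4Z,7S,8R)-7-bromo-5-chloro-8-ethyl-4-[(trimethylsilyl)oxy]-3,6,7,8-tetrahydro-2H-oxocin-2-yl]methoxy}dimethylsilane (trimethylsilyl enol ether) | CC(C)(C)[Si](C)(C)OC[C@H]1C/C(O[Si](C)(C)C)=C(/Cl)C[C@H](Br)[C@@H](CC)O1 | intermediate (not isolated)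
21 | (2R,4Z,7S,8R)-7-bromo-2-{[(tert-butyldimethylsilyl)oxy]methyl}-5-chloro-8-ethyl-3,6,7,8-tetrahydro-2H-oxocin-4-yl trifluoromethanesulfonate | CC(C)(C)[Si](C)(C)OC[C@H]1C/C(OS(=O)(=O)C(F)(F)F)=C(/Cl)C[C@H](Br)[C@@H](CC)O1 | intermediate
22 | tert-butyl{[(2R,4E,7S,8R)-7-bromo-5-chloro-8-ethyl-3,6,7,8-tetrahydro-2H-oxocin-2-yl]methoxy}dimethylsilane | CC(C)(C)[Si](C)(C)OC[C@H]1C/C=C(/Cl)C[C@H](Br)[C@@H](CC)O1 | intermediate
23 | [(2R,4E,7S,8R)-7-bromo-5-chloro-8-ethyl-3,6,7,8-tetrahydro-2H-oxocin-2-yl]methanol | OC[C@H]1C/C=C(/Cl)C[C@H](Br)[C@@H](CC)O1 | intermediate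
24 | (2R,4E,7S,8R)-7-bromo-5-chloro-8-ethyl-3,6,7,8-tetrahydro-2H-oxocine-2-carbaldehyde | O=C[C@H]1C/C=C(/Cl)C[C@H](Br)[C@@H](CC)O1 | intermediate
25 | (4R)-4-benzyl-3-(2-chloroacetyl)-1,3-oxazolidin-2-one | ClCC(=O)N1[C@H](Cc2ccccc2)COC1=O | starting material
26 | dibutylboron Z-enolate of 25 | Cl/C=C(\OB(CCCC)CCCC)N1[C@H](Cc2ccccc2)COC1=O | intermediate (not isolated)
27 | boron aldolate (O-dibutylboryl derivative of 28) | O=C(N1[C@H](Cc2ccccc2)COC1=O)[C@H](Cl)[C@@H](OB(CCCC)CCCC)[C@H]1C/C=C(/Cl)C[C@H](Br)[C@@H](CC)O1 | intermediate (not isolated)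
28 | (4R)-4-benzyl-3-[(2R,3S)-3-[(2R,4E,7S,8R)-7-bromo-5-chloro-8-ethyl-3,6,7,8-tetrahydro-2H-oxocin-2-yl]-2-chloro-3-hydroxypropanoyl]-1,3-oxazolidin-2-one | O=C(N1[C@H](Cc2ccccc2)COC1=O)[C@H](Cl)[C@@H](O)[C@H]1C/C=C(/Cl)C[C@H](Br)[C@@H](CC)O1 | intermediate
29 | (2R,3S)-3-[(2R,4E,7S,8R)-7-bromo-5-chloro-8-ethyl-3,6,7,8-tetrahydro-2H-oxocin-2-yl]-2-chloro-3-hydroxy-N-methoxy-N-methylpropanamide | CON(C)C(=O)[C@H](Cl)[C@@H](O)[C@H]1C/C=C(/Cl)C[C@H](Br)[C@@H](CC)O1 | intermediate
30 | (2R,3S)-3-[(2R,4E,7S,8R)-7-bromo-5-chloro-8-ethyl-3,6,7,8-tetrahydro-2H-oxocin-2-yl]-2-chloro-N-methoxy-N-methyl-3-[(triethylsilyl)oxy]propanamide | CON(C)C(=O)[C@H](Cl)[C@@H](O[Si](CC)(CC)CC)[C@H]1C/C=C(/Cl)C[C@H](Br)[C@@H](CC)O1 | intermediate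
31 | aluminium hemiaminal from 30 (O-diisobutylaluminium adduct; C4 configuration open) | CON(C)C(O[Al](CC(C)C)CC(C)C)[C@H](Cl)[C@@H](O[Si](CC)(CC)CC)[C@H]1C/C=C(/Cl)C[C@H](Br)[C@@H](CC)O1 | intermediate (not isolated)
32 | (2R,3S)-3-[(2R,4E,7S,8R)-7-bromo-5-chloro-8-ethyl-3,6,7,8-tetrahydro-2H-oxocin-2-yl]-2-chloro-3-[(triethylsilyl)oxy]propanal | O=C[C@H](Cl)[C@@H](O[Si](CC)(CC)CC)[C@H]1C/C=C(/Cl)C[C@H](Br)[C@@H](CC)O1 | intermediate
33 | 1,3-bis(triisopropylsilyl)prop-1-yne | CC(C)[Si](C(C)C)(C(C)C)C#CC[Si](C(C)C)(C(C)C)C(C)C | starting material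
34 | lithium β-silyl alkoxide from 32 and lithiated 33 (C3 and C4 configurations open) | CC(C)[Si](C(C)C)(C(C)C)C#CC([Si](C(C)C)(C(C)C)C(C)C)C([O-])[C@H](Cl)[C@@H](O[Si](CC)(CC)CC)[C@H]1C/C=C(/Cl)C[C@H](Br)[C@@H](CC)O1.[Li+] | intermediate (not isolated)
35 | triethyl{[(1S,2S,3Z)-1-[(2R,4E,7S,8R)-7-bromo-5-chloro-8-ethyl-3,6,7,8-tetrahydro-2H-oxocin-2-yl]-2-chloro-6-[tri(propan-2-yl)silyl]hex-3-en-5-yn-1-yl]oxy}silane | CC(C)[Si](C(C)C)(C(C)C)C#C/C=C\[C@H](Cl)[C@@H](O[Si](CC)(CC)CC)[C@H]1C/C=C(/Cl)C[C@H](Br)[C@@H](CC)O1 | intermediate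
36 | (1S,2S,3Z)-1-[(2R,4E,7S,8R)-7-bromo-5-chloro-8-ethyl-3,6,7,8-tetrahydro-2H-oxocin-2-yl]-2-chlorohex-3-en-5-yn-1-ol | C#C/C=C\[C@H](Cl)[C@@H](O)[C@H]1C/C=C(/Cl)C[C@H](Br)[C@@H](CC)O1 | target

Total step count: 19. Longest linear sequence: 19 steps (1 to 36).

Steps most likely to fail

Step 9 (the proposed ring closure). 1,6-Hydrogen transfer from the allylic C13–H, oligomerisation or 7-exo attack may outrun the 8-endo closure, and bromine transfer at C12 may show poor facial selectivity. The fallback uses known chemistry and closes the ring at C9=C10 by ring-closing metathesis instead; it sets out from 8 and comes back at 22. Ozonolysis of 8 (O3, CH2Cl2, −78 °C; Me2S) should give the aldehyde (4S)-4-benzyl-3-(2-{[(2R)-1-oxobutan-2-yl]oxy}acetyl)-1,3-oxazolidin-2-one F1. Chelation-controlled addition of tributyl(2-chloroallyl)stannane (MgBr2·OEt2, CH2Cl2, −78 °C) should then give the 12,13-syn alcohol (4S)-4-benzyl-3-(2-{[(3R,4R)-6-chloro-4-hydroxyhept-6-en-3-yl]oxy}acetyl)-1,3-oxazolidin-2-one F2. Appel bromination with inversion (CBr4, P(n-Oct)3, toluene, 70 °C) should give the bromide (4S)-4-benzyl-3-(2-{[(3R,4S)-4-bromo-6-chlorohept-6-en-3-yl]oxy}acetyl)-1,3-oxazolidin-2-one F3. Auxiliary alkylation (NaN(SiMe3)2, allyl iodide, THF, −78 to −45 °C) sets C7 and should give (4S)-4-benzyl-3-[(2R)-2-{[(3R,4S)-4-bromo-6-chlorohept-6-en-3-yl]oxy}pent-4-enoyl]-1,3-oxazolidin-2-one F4. Reduction (NaBH4, THF/H2O) should give (2R)-2-{[(3R,4S)-4-bromo-6-chlorohept-6-en-3-yl]oxy}pent-4-en-1-ol F5, and silylation (TBSCl, imidazole, DMF) the diene {[(2R)-2-{[(3R,4S)-4-bromo-6-chlorohept-6-en-3-yl]oxy}pent-4-en-1-yl]oxy}(tert-butyl)dimethylsilane F6. Ring-closing metathesis of the 2-chloroalkene with the allyl group (second-generation Grubbs catalyst, CH2Cl2, reflux, high dilution) should then give 22.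

Step 10 (reductive enol triflation). Once fluoride frees the α-chloro enolate, transannular displacement of the C12 bromide (cyclopropane formation) or loss of the ring oxygen by β-elimination may compete with O-triflation. The fallback avoids any enolate; it sets out from 19 and comes back at 22, skipping 21. Treatment of 19 with hydrazine hydrate and KOAc in ethanol (Wharton-type eliminative reduction of an α-halo ketone) should give the hydrazone tert-butyl{[(2R,7S,8R)-7-bromo-5,5-dichloro-8-ethyl-4-hydrazinylideneoxocan-2-yl]methoxy}dimethylsilane F7. F7 should lose HCl to a vinyl diazene and then dinitrogen, giving the C9–H chloroalkene 22 directly.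

Step 18 (Peterson olefination of the α-chloro aldehyde). Epimerisation at C5, loss of HCl, epoxide closure of the intermediate alkoxide onto C5 or erosion of the Z selectivity may occur. The fallback sets out from 32 and comes back at 35. Stork–Zhao olefination (Ph3PCH2I iodide, NaN(SiMe3)2, THF, −78 °C) should give the Z-vinyl iodide triethyl{[(1S,2S,3Z)-1-[(2R,4E,7S,8R)-7-bromo-5-chloro-8-ethyl-3,6,7,8-tetrahydro-2H-oxocin-2-yl]-2-chloro-4-iodobut-3-en-1-yl]oxy}silane F8. Sonogashira coupling with (triisopropylsilyl)acetylene (Pd(PPh3)4, CuI, i-Pr2NH, rt, short reaction time) should then give 35.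

Further compounds
F1 | step 9 | (4S)-4-benzyl-3-(2-{[(2R)-1-oxobutan-2-yl]oxy}acetyl)-1,3-oxazolidin-2-one | CC[C@H](C=O)OCC(=O)N1[C@@H](Cc2ccccc2)COC1=O
F2 | step 9 | (4S)-4-benzyl-3-(2-{[(3R,4R)-6-chloro-4-hydroxyhept-6-en-3-yl]oxy}acetyl)-1,3-oxazolidin-2-one | CC[C@H]([C@H](O)CC(Cl)=C)OCC(=O)N1[C@@H](Cc2ccccc2)COC1=O
F3 | step 9 | (4S)-4-benzyl-3-(2-{[(3R,4S)-4-bromo-6-chlorohept-6-en-3-yl]oxy}acetyl)-1,3-oxazolidin-2-one | CC[C@H]([C@@H](Br)CC(Cl)=C)OCC(=O)N1[C@@H](Cc2ccccc2)COC1=O
F4 | step 9 | (4S)-4-benzyl-3-[(2R)-2-{[(3R,4S)-4-bromo-6-chlorohept-6-en-3-yl]oxy}pent-4-enoyl]-1,3-oxazolidin-2-one | C=CC[C@@H](O[C@H](CC)[C@@H](Br)CC(Cl)=C)C(=O)N1[C@@H](Cc2ccccc2)COC1=O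
F5 | step 9 | (2R)-2-{[(3R,4S)-4-bromo-6-chlorohept-6-en-3-yl]oxy}pent-4-en-1-ol | C=CC[C@@H](O[C@H](CC)[C@@H](Br)CC(Cl)=C)CO
F6 | step 9 | {[(2R)-2-{[(3R,4S)-4-bromo-6-chlorohept-6-en-3-yl]oxy}pent-4-en-1-yl]oxy}(tert-butyl)dimethylsilane | C=CC[C@@H](O[C@H](CC)[C@@H](Br)CC(Cl)=C)CO[Si](C)(C)C(C)(C)C
F7 | step 10 | tert-butyl{[(2R,7S,8R)-7-bromo-5,5-dichloro-8-ethyl-4-hydrazinylideneoxocan-2-yl]methoxy}dimethylsilane | CC(C)(C)[Si](C)(C)OC[C@H]1CC(=NN)C(Cl)(Cl)C[C@H](Br)[C@@H](CC)O1
F8 | step 18 | triethyl{[(1S,2S,3Z)-1-[(2R,4E,7S,8R)-7-bromo-5-chloro-8-ethyl-3,6,7,8-tetrahydro-2H-oxocin-2-yl]-2-chloro-4-iodobut-3-en-1-yl]oxy}silane | I/C=C\[C@H](Cl)[C@@H](O[Si](CC)(CC)CC)[C@H]1C/C=C(/Cl)C[C@H](Br)[C@@H](CC)O1
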